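## Retrosynthetic overview

- Feature: in the coumarin, C2–C3–C4–C4a–C8a–C8–C7–C6–C5–CH3 is one straight ten-carbon chain. Its alternate carbons C2, C4, C8a and (before aromatisation) C5 carry oxygen, C7 is the one such position without it, and the C4a–C5 bond folds the chain into the benzene ring.
- Benzene ring (C4a, C5, C6, C7, C8, C8a) first: TiCl4 [3+3] annulation of a tris(silyloxy)triene (C2 to C8) with 4-methoxybut-3-en-2-one (C7, C6, C5, CH3), forming C8–C7 and C4a–C5. Pyranone ring second, by O1–C2 lactonisation.
- O4–C1′ by Mitsunobu etherification with a C10 diol built from a 4-silyloxybut-2-ynoate: syn-carbocupration fixes the 2′Z alkene; Shi epoxidation and epoxide-to-allylic-alcohol isomerisation fix 6′R.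
- C6′–OOH by SN2 inversion of the 6′R mesylate with H2O2 (gives 6′S), then desilylation.

Key step: step 4

Remark: the side chain is numbered C1′ (OCH2) to C8′ (=CH2); by the CIP rules the target is (2′Z,6′S). The enol ether geometries of 3 and 4 are drawn arbitrarily because they disappear on aromatisation.

## Route

Step 1
Reactants: 1 4-hydroxy-6-methyl-2H-pyran-2-one
Product: 2 methyl 3,5-dioxohexanoate
Conditions: Mg(OMe)2, MeOH, reflux; then cold 1 M HCl
Reagents that add atoms: methanol, CO (delivered as Mg(OMe)2, C[O-].C[O-].[Mg+2])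
Why: Methoxide opens the lactone by acyl substitution at C2 (ring-opening methanolysis), and the magnesium chelate of the resulting 3,5-diketo ester should protect it from retro-Claisen cleavage.

Step 2
Reactants: 2 methyl 3,5-dioxohexanoate
Product: 3 methyl (2Z,4Z)-3,5-bis(trimethylsilyloxy)hexa-2,4-dienoate (one geometry drawn, a mixture is acceptable)
Conditions: Me3SiCl (2.6 equiv), Et3N (2.6 equiv), toluene, 20 °C; filtered under argon, used crude
Reagents that add atoms: chlorotrimethylsilane, C[Si](C)(C)Cl
Why: Both 1,3-dicarbonyl units are enolised enough for O-silylation by Me3SiCl/Et3N (silyl enol ether formation), which should give the conjugated bis(silyl enol ether).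

Step 3
Reactants: 3 methyl (2Z,4Z)-3,5-bis(trimethylsilyloxy)hexa-2,4-dienoate
Product: 4 1-methoxy-1,3,5-tris(trimethylsilyloxy)hexa-1,3,5-triene ((1Z,3Z) isomer drawn)
Conditions: LiN(i-Pr)2 (LDA, 1.3 equiv), THF, −78 °C; Me3SiCl, −78 → 20 °C; salts removed in hexane, used at once
Reagents that add atoms: chlorotrimethylsilane, C[Si](C)(C)Cl
Why: LDA removes a proton from the terminal methyl group (vinylogous deprotonation) and the extended trienolate is trapped on the ester oxygen, as in the second stage of the standard preparation of 1,3-bis(silyloxy)dienes.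

Step 4
Reactants: 4 1-methoxy-1,3,5-tris(trimethylsilyloxy)hexa-1,3,5-triene; 5 (E)-4-methoxybut-3-en-2-one
Product: 8 methyl 3-(2-hydroxy-6-methylphenyl)-3-oxopropanoate, via open-chain conjugate adduct 6 (not isolated), via cyclohexanone aldol adduct 7 (not isolated)
Conditions: 4 (1.3 equiv), TiCl4 (1.1 equiv), 4 Å MS, CH2Cl2, −78 → 20 °C; then 10% aq. HCl
Reagents that add atoms: none
Why: TiCl4 binds the carbonyl oxygen of vinylogous ester 5, and the terminal CH2 of triene 4, its most electron-rich and least hindered carbon, adds to the methoxy-bearing β-carbon in a vinylogous Mukaiyama–Michael step that forms C8–C7 and gives 6. The internal carbon of the remaining 3-silyloxy-diene (future C4a) then attacks the titanium-activated methyl ketone (future C5) in an intramolecular Mukaiyama aldol, a 6-(enolexo)-exo-trig closure that forms C4a–C5 and the only new ring, giving aldolate 7. Loss of methanol from C7 and of the tertiary oxygen from C5, followed by enolisation of the C8a ketone, aromatises the ring, and the ketene silyl acetal is hydrolysed to the methyl ester on acidic work-up. The closest known reaction type is the TiCl4-mediated formal [3+3] cyclocondensation of 1,3-bis(silyloxy)buta-1,3-dienes with 3-alkoxy- or 3-silyloxy-enones to salicylates, of which this is the vinylogous triketide case; no stereocentre remains in 8. The step needs the 5-methyl rather than 7-methyl orientation and closure through C4a only: the first should follow because the most nucleophilic terminus pairs with the Lewis-acid-activated β-position before the ketone is engaged, the second because closure from the ester α-carbon would have to make an eight-membered ring.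

Step 5
Reactants: 8 methyl 3-(2-hydroxy-6-methylphenyl)-3-oxopropanoate
Product: 9 4-hydroxy-5-methyl-2H-chromen-2-one
Conditions: p-TsOH·H2O (cat.), toluene, reflux, methanol distilled off
Reagents that add atoms: none
Why: The phenol attacks the ester carbonyl in an acid-catalysed 6-exo-trig transesterification (lactonisation), and the chromane-2,4-dione formed is stabilised as the enolic 4-hydroxycoumarin.

Step 6
Reactants: 10 tert-butyldimethyl(prop-2-yn-1-yloxy)silane
Product: 11 propan-2-yl 4-[(tert-butyldimethylsilyl)oxy]but-2-ynoate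
Conditions: n-BuLi, THF, −78 °C; i-PrOCOCl, −78 → 0 °C
Reagents that add atoms: isopropyl chloroformate, CC(C)OC(=O)Cl
Why: C-acylation of the lithium acetylide with a chloroformate gives the ynoate, and the isopropyl ester is chosen so that the later Al(OiPr)3 step cannot scramble the ester group.

Step 7
Reactants: 12 5-bromo-2-methylpent-2-ene; 11 propan-2-yl 4-[(tert-butyldimethylsilyl)oxy]but-2-ynoate
Product: 14 propan-2-yl (2Z)-3-{[(tert-butyldimethylsilyl)oxy]methyl}-7-methylocta-2,6-dienoate, via 4-methylpent-3-enylmagnesium bromide 13 (not isolated)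
Conditions: Mg, THF, 20–40 °C; CuBr·SMe2 (0.5 equiv per RMgBr), THF, −40 °C; then 11, −78 °C; sat. aq. NH4Cl at −78 °C
Reagents that add atoms: none
Why: Organocuprate conjugate addition to the 2-ynoate is a syn-carbocupration that places the new alkyl group and the incoming proton cis, so the ester and the silyloxymethyl group should end up cis (2Z), and the cold quench prevents equilibration of the alkenylcopper/allenoate.

Step 8
Reactants: 14 propan-2-yl (2Z)-3-{[(tert-butyldimethylsilyl)oxy]methyl}-7-methylocta-2,6-dienoate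
Product: 15 propan-2-yl (2Z)-3-{[(tert-butyldimethylsilyl)oxy]methyl}-5-[(2R)-3,3-dimethyloxiran-2-yl]pent-2-enoate
Conditions: D-fructose-derived Shi ketone (1,2:4,5-di-O-isopropylidene-β-D-erythro-2,3-hexodiulo-2,6-pyranose, 0.3 equiv), Oxone (2KHSO5·KHSO4·K2SO4), K2CO3, Bu4NHSO4, Na2B4O7/Na2EDTA buffer, MeCN–CH2(OMe)2, 0 °C
Reagents that add atoms: potassium peroxymonosulfate KHSO5 (as Oxone), [K+].[O-]S(=O)(=O)OO
Why: In this Shi asymmetric epoxidation the chiral dioxirane attacks only the electron-rich 6,7-alkene (the enoate is inert), and the spiro transition state of the D-fructose-derived ketone should deliver oxygen to the face that gives the (R)-epoxide, as for other 2-methylalk-2-enes.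

Step 9
Reactants: 15 propan-2-yl (2Z)-3-{[(tert-butyldimethylsilyl)oxy]methyl}-5-[(2R)-3,3-dimethyloxiran-2-yl]pent-2-enoate
Product: 16 propan-2-yl (2Z,6R)-3-{[(tert-butyldimethylsilyl)oxy]methyl}-6-hydroxy-7-methylocta-2,7-dienoate
Conditions: Al(OiPr)3 (2 equiv), toluene, 110 °C; aq. potassium sodium tartrate
Reagents that add atoms: none
Why: Al(OiPr)3 coordinates the epoxide oxygen and removes a methyl proton of the tertiary carbon through a cyclic syn-elimination (epoxide to allylic alcohol isomerisation) that breaks only the C7–O bond, so the C6–O bond and its (R) configuration are carried over unchanged.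

Step 10
Reactants: 16 propan-2-yl (2Z,6R)-3-{[(tert-butyldimethylsilyl)oxy]methyl}-6-hydroxy-7-methylocta-2,7-dienoate
Product: 17 (2Z,6R)-3-{[(tert-butyldimethylsilyl)oxy]methyl}-7-methylocta-2,7-diene-1,6-diol
Conditions: i-Bu2AlH (3.5 equiv), CH2Cl2, −78 → 0 °C; aq. potassium sodium tartrate
Reagents that add atoms: none
Why: 1,2-Reduction of the conjugated ester by i-Bu2AlH should give the primary allylic alcohol without touching the alkene geometry, the silyl ether or the carbinol centre.

Step 11
Reactants: 9 4-hydroxy-5-methyl-2H-chromen-2-one; 17 (2Z,6R)-3-{[(tert-butyldimethylsilyl)oxy]methyl}-7-methylocta-2,7-diene-1,6-diol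
Product: 18 4-{[(2Z,6R)-3-{[(tert-butyldimethylsilyl)oxy]methyl}-6-hydroxy-7-methylocta-2,7-dien-1-yl]oxy}-5-methyl-2H-chromen-2-one
Conditions: PPh3 (1.1 equiv), DIAD (1.1 equiv, added last and slowly), THF, 0 → 20 °C
Reagents that add atoms: none
Why: In this Mitsunobu reaction the acidic 4-hydroxycoumarin protonates the betaine, the unhindered primary allylic alcohol is activated in preference to the hindered secondary one, and the coumarin-4-olate should displace the oxyphosphonium group through O4 by SN2.

Step 12
Reactants: 18 4-{[(2Z,6R)-3-{[(tert-butyldimethylsilyl)oxy]methyl}-6-hydroxy-7-methylocta-2,7-dien-1-yl]oxy}-5-methyl-2H-chromen-2-one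
Product: 19 (3R,6Z)-6-{[(tert-butyldimethylsilyl)oxy]methyl}-2-methyl-8-[(5-methyl-2-oxo-2H-chromen-4-yl)oxy]octa-1,6-dien-3-yl methanesulfonate
Conditions: MsCl (1.2 equiv), Et3N (1.5 equiv), CH2Cl2, −30 °C; cold NaHCO3 wash, used crude at once
Reagents that add atoms: methanesulfonyl chloride, CS(=O)(=O)Cl
Why: Mesylation takes place at oxygen, so the (R) configuration is kept while the hydroxyl becomes a leaving group.

Step 13
Reactants: 19 (3R,6Z)-6-{[(tert-butyldimethylsilyl)oxy]methyl}-2-methyl-8-[(5-methyl-2-oxo-2H-chromen-4-yl)oxy]octa-1,6-dien-3-yl methanesulfonate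
Product: 20 4-{[(2Z,6S)-3-{[(tert-butyldimethylsilyl)oxy]methyl}-6-hydroperoxy-7-methylocta-2,7-dien-1-yl]oxy}-5-methyl-2H-chromen-2-one
Conditions: 50% aq. H2O2 (about 40 equiv), KOH (1.1 equiv), MeOH–THF, 0 °C; pH 7 phosphate buffer
Reagents that add atoms: hydrogen peroxide, OO
Why: Hydroperoxide anion, a strong but weakly basic α-effect nucleophile, should displace the secondary allylic mesylate by direct SN2 with inversion ((R) to (S)), the known route from optically active secondary mesylates to inverted hydroperoxides, while excess H2O2 suppresses dialkyl peroxide formation and the low temperature and near-stoichiometric base spare the lactone.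

Step 14
Reactants: 20 4-{[(2Z,6S)-3-{[(tert-butyldimethylsilyl)oxy]methyl}-6-hydroperoxy-7-methylocta-2,7-dien-1-yl]oxy}-5-methyl-2H-chromen-2-one
Product: 21 4-{[(2Z,6S)-6-hydroperoxy-3-(hydroxymethyl)-7-methylocta-2,7-dien-1-yl]oxy}-5-methyl-2H-chromen-2-one (CNP0171309.1)
Conditions: HF·pyridine, pyridine, THF, 0 → 20 °C; aq. NaHCO3
Reagents that add atoms: none
Why: Fluoride-assisted cleavage of the primary silyl ether under buffered, weakly acidic conditions should leave the allylic hydroperoxide, the allyl coumarinyl ether and the lactone intact.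

## Compound list

1 | 4-hydroxy-6-methyl-2H-pyran-2-one | Cc1cc(O)cc(=O)o1 | starting material
2 | methyl 3,5-dioxohexanoate | COC(=O)CC(=O)CC(C)=O | intermediate
3 | methyl (2Z,4Z)-3,5-bis(trimethylsilyloxy)hexa-2,4-dienoate (one geometry drawn) | COC(=O)/C=C(O[Si](C)(C)C)/C=C(/C)O[Si](C)(C)C | intermediate
4 | 1-methoxy-1,3,5-tris(trimethylsilyloxy)hexa-1,3,5-triene ((1Z,3Z) drawn) | C=C(O[Si](C)(C)C)/C=C(O[Si](C)(C)C)/C=C(/OC)O[Si](C)(C)C | intermediate
5 | (E)-4-methoxybut-3-en-2-one | CO/C=C/C(C)=O | starting material
6 | 1,7-dimethoxy-1,3-bis(trimethylsilyloxy)deca-1,3-diene-5,9-dione (open-chain conjugate adduct, drawn with the C9 ketone free; titanium enolate in the flask; geometry and C7 configuration undefined) | COC(O[Si](C)(C)C)=CC(O[Si](C)(C)C)=CC(=O)CC(OC)CC(C)=O | intermediate (not isolated)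
7 | 1-(2-hydroxy-4-methoxy-2-methyl-6-oxocyclohexyl)-3-methoxy-3-(trimethylsilyloxy)prop-2-en-1-one (aldol adduct, drawn as the free tertiary alcohol; titanium alkoxide in the flask; diastereomer mixture) | COC(O[Si](C)(C)C)=CC(=O)C1C(=O)CC(OC)CC1(C)O | intermediate (not isolated)
8 | methyl 3-(2-hydroxy-6-methylphenyl)-3-oxopropanoate | COC(=O)CC(=O)c1c(C)cccc1O | intermediate
9 | 4-hydroxy-5-methyl-2H-chromen-2-one | Cc1cccc2oc(=O)cc(O)c12 | intermediate
10 | tert-butyldimethyl(prop-2-yn-1-yloxy)silane | C#CCO[Si](C)(C)C(C)(C)C | starting material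
11 | propan-2-yl 4-[(tert-butyldimethylsilyl)oxy]but-2-ynoate | CC(C)OC(=O)C#CCO[Si](C)(C)C(C)(C)C | intermediate
12 | 5-bromo-2-methylpent-2-ene | CC(C)=CCCBr | starting material
13 | 4-methylpent-3-enylmagnesium bromide | CC(C)=CCC[Mg]Br | intermediate (not isolated)
14 | propan-2-yl (2Z)-3-{[(tert-butyldimethylsilyl)oxy]methyl}-7-methylocta-2,6-dienoate | CC(C)OC(=O)/C=C(/CCC=C(C)C)CO[Si](C)(C)C(C)(C)C | intermediate
15 | propan-2-yl (2Z)-3-{[(tert-butyldimethylsilyl)oxy]methyl}-5-[(2R)-3,3-dimethyloxiran-2-yl]pent-2-enoate | CC(C)OC(=O)/C=C(/CC[C@H]1OC1(C)C)CO[Si](C)(C)C(C)(C)C | intermediate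
16 | propan-2-yl (2Z,6R)-3-{[(tert-butyldimethylsilyl)oxy]methyl}-6-hydroxy-7-methylocta-2,7-dienoate | CC(C)OC(=O)/C=C(/CC[C@@H](O)C(C)=C)CO[Si](C)(C)C(C)(C)C | intermediate
17 | (2Z,6R)-3-{[(tert-butyldimethylsilyl)oxy]methyl}-7-methylocta-2,7-diene-1,6-diol | OC/C=C(/CC[C@@H](O)C(C)=C)CO[Si](C)(C)C(C)(C)C | intermediate
18 | 4-{[(2Z,6R)-3-{[(tert-butyldimethylsilyl)oxy]methyl}-6-hydroxy-7-methylocta-2,7-dien-1-yl]oxy}-5-methyl-2H-chromen-2-one | C=C(C)[C@H](O)CC/C(=C/COc1cc(=O)oc2cccc(C)c12)CO[Si](C)(C)C(C)(C)C | intermediate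
19 | (3R,6Z)-6-{[(tert-butyldimethylsilyl)oxy]methyl}-2-methyl-8-[(5-methyl-2-oxo-2H-chromen-4-yl)oxy]octa-1,6-dien-3-yl methanesulfonate | C=C(C)[C@H](OS(C)(=O)=O)CC/C(=C/COc1cc(=O)oc2cccc(C)c12)CO[Si](C)(C)C(C)(C)C | intermediate
20 | 4-{[(2Z,6S)-3-{[(tert-butyldimethylsilyl)oxy]methyl}-6-hydroperoxy-7-methylocta-2,7-dien-1-yl]oxy}-5-methyl-2H-chromen-2-one | C=C(C)[C@H](CC/C(=C/COc1cc(=O)oc2cccc(C)c12)CO[Si](C)(C)C(C)(C)C)OO | intermediate
21 | 4-{[(2Z,6S)-6-hydroperoxy-3-(hydroxymethyl)-7-methylocta-2,7-dien-1-yl]oxy}-5-methyl-2H-chromen-2-one | C=C(C)[C@H](CC/C(=C/COc1cc(=O)oc2cccc(C)c12)CO)OO | target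

## Step count and risks

Total step count: 14. Longest linear sequence: 9 steps (steps 1–5 then 11–14, or steps 6–10 then 11–14).

**Step 13 (hydroperoxide displacement).** The allylic mesylate may ionise or be attacked at the terminal methylene (SN2′), which would erode the configuration at C6′ and transpose the allyl system. It may also undergo a 1,3-shift before use, and the peroxide anion may attack the lactone. The fallback sets out from 14 and 9 and comes back at 20, giving up the SN2 step for a photo-oxygenation. Compound 14 would be reduced with i-Bu2AlH to (2Z)-3-{[(tert-butyldimethylsilyl)oxy]methyl}-7-methylocta-2,6-dien-1-ol F1, which would be joined to 9 under the Mitsunobu conditions of step 11 to give 4-{[(2Z)-3-{[(tert-butyldimethylsilyl)oxy]methyl}-7-methylocta-2,6-dien-1-yl]oxy}-5-methyl-2H-chromen-2-one F2. Schenck ene reaction with singlet oxygen (O2, 5,10,15,20-tetraphenylporphyrin, visible light, CH2Cl2, 0 °C) should attack only the electron-rich terminal alkene, since the 2′,3′-alkene is deactivated by its two allylic oxygens. It should give racemic 4-{[(2Z)-3-{[(tert-butyldimethylsilyl)oxy]methyl}-6-hydroperoxy-7-methylocta-2,7-dien-1-yl]oxy}-5-methyl-2H-chromen-2-one F3 together with the regioisomeric tertiary hydroperoxide 4-{[(2Z,5E)-3-{[(tert-butyldimethylsilyl)oxy]methyl}-7-hydroperoxy-7-methylocta-2,5-dien-1-yl]oxy}-5-methyl-2H-chromen-2-one F4. F4 would be removed on silica and the enantiomers of F3 separated by preparative HPLC on a chiral stationary phase; the (S)-enantiomer is 20.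

**Step 4 (key annulation).** The triene may be protodesilylated or oligomerised by TiCl4 before it reacts, or may attack first through an internal carbon, so that little arene forms. The fallback sets out from 5 and comes back at 9, keeping the same ring construction with a one-unit-shorter, well-precedented diene. Compound 5 would be condensed under the TiCl4 conditions with 2,4-bis(trimethylsilyloxy)penta-1,3-diene F5 (from commercial 4-(trimethylsilyloxy)pent-3-en-2-one, LDA, Me3SiCl) to give 1-(2-hydroxy-6-methylphenyl)ethan-1-one F6. C-Acylation of its enolate with diethyl carbonate (NaH, toluene, reflux) and lactonisation in the same flask should then give 9 directly, bypassing 8.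

**Step 11 (Mitsunobu etherification).** The ambident coumarin-4-olate may be alkylated at C3 or at the lactone carbonyl oxygen (2-alkoxychromone) instead of the peri-hindered O4, and the secondary hydroxyl may be partly activated. The fallback sets out from 9 and 17 and comes back at 18, reversing the polarity of the coupling. Compound 9 would be converted with POCl3 (BnEt3NCl, MeCN, reflux) into 4-chloro-5-methyl-2H-chromen-2-one F7. The primary alkoxide of 17 (one equivalent of NaN(SiMe3)2, THF, −78 °C, kept cold to avoid silyl migration) would then displace chloride at C4 by addition–elimination, which can only give the O4 ether 18.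

## Further compounds

F1 | step 13 | (2Z)-3-{[(tert-butyldimethylsilyl)oxy]methyl}-7-methylocta-2,6-dien-1-ol | OC/C=C(/CCC=C(C)C)CO[Si](C)(C)C(C)(C)C
F2 | step 13 | 4-{[(2Z)-3-{[(tert-butyldimethylsilyl)oxy]methyl}-7-methylocta-2,6-dien-1-yl]oxy}-5-methyl-2H-chromen-2-one | CC(C)=CCC/C(=C/COc1cc(=O)oc2cccc(C)c12)CO[Si](C)(C)C(C)(C)C
F3 | step 13 | racemic 4-{[(2Z)-3-{[(tert-butyldimethylsilyl)oxy]methyl}-6-hydroperoxy-7-methylocta-2,7-dien-1-yl]oxy}-5-methyl-2H-chromen-2-one | C=C(C)C(CC/C(=C/COc1cc(=O)oc2cccc(C)c12)CO[Si](C)(C)C(C)(C)C)OO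
F4 | step 13 | 4-{[(2Z,5E)-3-{[(tert-butyldimethylsilyl)oxy]methyl}-7-hydroperoxy-7-methylocta-2,5-dien-1-yl]oxy}-5-methyl-2H-chromen-2-one | CC(C)(OO)/C=C/C/C(=C/COc1cc(=O)oc2cccc(C)c12)CO[Si](C)(C)C(C)(C)C
F5 | step 4 | 2,4-bis(trimethylsilyloxy)penta-1,3-diene | C=C(O[Si](C)(C)C)C=C(C)O[Si](C)(C)C
F6 | step 4 | 1-(2-hydroxy-6-methylphenyl)ethan-1-one | CC(=O)c1c(C)cccc1O
F7 | step 11 | 4-chloro-5-methyl-2H-chromen-2-one | Cc1cccc2oc(=O)cc(Cl)c12
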